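**Plan**

1. Retrosynthetic cuts: the C12 acid back to the terminal E-methyl group (three oxidations); then the O1–C2 bond and the C7–OH bond in one operation (key step); then C3–C3a (C-alkylation); then the epoxide C–O bonds (allylic alcohol).
2. Forward order: (2Z,6E)-farnesol is made into a cis-epoxy iodide and joined to a purchased six-membered ring (lithiated 1,5-dimethoxycyclohexa-1,4-diene). Mono-hydrolysis gives a 2-alkyl-3-methoxycyclohexenone; the dihydrofuran, the only ring made, is closed last; the chain terminus is oxidised at the end.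
3. Enabling feature: in the target O1 sits on C7a, the β-carbon of the enone C4(=O)–C3a=C7a, and the hydroxyl on the neighbouring γ-carbon C7. The kinetic α′-enolate of the cyclohexenone has its oxygen on the future C7a and its enolate carbon at the future C7.
4. O-alkylation of that enolate by the side-chain epoxide therefore closes ring O1–C2–C3–C3a–C7a, moves the carbonyl to C4 and leaves a C7=C7a enol ether that is hydroxylated in the same flask. The OMe group is the helper and leaves as MeBr.
5. Stereochemistry: one catalytic Sharpless epoxidation sets the cis-epoxide. The carbinol centre is kept, C2 arises by SN2 inversion, and C7 by substrate control (oxidant anti to the C2 substituent).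

Key step: step 5

Assumption: the like relation of C2 (S) and the carbinol carbon (S) corresponds to anti opening of a cis-epoxide, so the chain is taken from (2Z,6E)-farnesol, assumed purchasable as the single geometric isomer.

**Step 1**
Reactants: 1 (2Z,6E)-farnesol
Product: 2 [(2R,3S)-3-[(3E)-4,8-dimethylnona-3,7-dien-1-yl]-3-methyloxiran-2-yl]methanol
Conditions: Ti(OiPr)4 (10 mol%), D-(−)-diethyl tartrate (12 mol%), tBuOOH (decane), 4 Å MS, CH2Cl2, −20 °C
Reagents that add atoms: tert-butyl hydroperoxide, CC(C)(C)OO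
Why: Sharpless asymmetric epoxidation is directed by the allylic hydroxyl, so only the 2,3-alkene should react, and with D-(−)-tartrate the Z-allylic alcohol should be epoxidised on the face that gives the (2R,3S) cis-epoxide, which fixes both side-chain stereocentres in one catalytic event.

**Step 2**
Reactants: 2 [(2R,3S)-3-[(3E)-4,8-dimethylnona-3,7-dien-1-yl]-3-methyloxiran-2-yl]methanol
Product: 3 (2S,3S)-3-[(3E)-4,8-dimethylnona-3,7-dien-1-yl]-2-(iodomethyl)-3-methyloxirane
Conditions: I2, PPh3, imidazole, CH2Cl2, 0 °C, dark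
Reagents that add atoms: iodine, II
Why: Appel-type iodination replaces the primary hydroxyl by SN2 at the CH2 carbon under buffered conditions that should leave the trisubstituted epoxide and both stereocentres untouched (the descriptor at C2 changes only because iodine raises the CIP rank of CH2I).

**Step 3**
Reactants: 3 (2S,3S)-3-[(3E)-4,8-dimethylnona-3,7-dien-1-yl]-2-(iodomethyl)-3-methyloxirane; 4 1,5-dimethoxycyclohexa-1,4-diene
Product: 6 (2R,3S)-2-[(2,6-dimethoxycyclohexa-2,5-dien-1-yl)methyl]-3-[(3E)-4,8-dimethylnona-3,7-dien-1-yl]-3-methyloxirane, via lithium 1,5-dimethoxycyclohexadienide 5 (not isolated)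
Conditions: 4 (1.3 equiv), tBuLi (1.2 equiv), THF, −78 °C; DMPU; then 3, −78 → −20 °C
Reagents that add atoms: none
Why: deprotonation of the bis-enol ether between its two methoxy-bearing carbons and alkylation of the resulting cyclohexadienyl anion at that central carbon by a primary halide is the established entry to 2-alkylcyclohexane-1,3-dione bis-enol ethers (SN2 at the non-stereogenic CH2I carbon), and the soft delocalised carbanion should displace iodide faster than it attacks the hindered epoxide carbons.

**Step 4**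
Reactants: 6 (2R,3S)-2-[(2,6-dimethoxycyclohexa-2,5-dien-1-yl)methyl]-3-[(3E)-4,8-dimethylnona-3,7-dien-1-yl]-3-methyloxirane
Product: 8 2-{[(2R,3S)-3-[(3E)-4,8-dimethylnona-3,7-dien-1-yl]-3-methyloxiran-2-yl]methyl}-3-methoxycyclohex-2-en-1-one, via deconjugated ketone 7 (not isolated)
Conditions: PPTS (10 mol%), H2O (2 equiv), THF, 0 °C → rt; then DBU (0.3 equiv), 0 °C
Reagents that add atoms: water, O
Why: enol ether hydrolysis with a weak acid and a limited amount of water removes one of the two equivalent methyl enol ethers much faster than the epoxide is activated, and base-mediated conjugation of the β,γ-unsaturated ketone then gives the vinylogous ester, whose remaining OMe blocks one dione oxygen so that the free dione, which would open the epoxide without regiocontrol, is never formed.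

**Step 5**
Reactants: 8 2-{[(2R,3S)-3-[(3E)-4,8-dimethylnona-3,7-dien-1-yl]-3-methyloxiran-2-yl]methyl}-3-methoxycyclohex-2-en-1-one
Product: 14 (2S,7R)-7-hydroxy-2-[(2S,5E)-2-hydroxy-6,10-dimethylundeca-5,9-dien-2-yl]-3,5,6,7-tetrahydro-1-benzofuran-4(2H)-one, via lithium dienolate 9 (not isolated), via bicyclic lithium alkoxide 10 (not isolated), via silylated dienyl ether 11 (not isolated), via 7,7a-epoxide 12 (not isolated), via lithium 7-alkoxide 13 (not isolated)
Conditions: LiN(iPr)2 (1.1 equiv), THF, −78 °C; DMPU, −78 → 0 °C; Me3SiCl, −78 °C; volatiles off, CH2Cl2; DMDO (acetone, 1.05 equiv), −78 °C; LiBr, THF, −78 → 0 °C; 0.5 M HCl, 0 °C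
Reagents that add atoms: dimethyldioxirane, CC1(C)OO1
Why: Proposed new method: LiN(iPr)2 removes the kinetic α′-proton of 8 (Stork–Danheiser regiochemistry), the enolate oxygen, the only anionic oxygen because the other one is capped as OMe, opens the epoxide at its secondary carbon by SN2, and the 1,3-dialkoxydiene 11 formed after silylation of the tertiary alkoxide is epoxidised by DMDO at its terminal C7=C7a bond, after which bromide removes the methyl group from the resulting oxocarbenium ion and unveils the C4 ketone without water ever adding at C7a. The closest known reactions are the base-mediated 5-exo cyclisation of 2-(2,3-epoxyalkyl)phenoxides and 1,3-dione enolates to 2-(1-hydroxyalkyl)dihydrofurans and the Rubottom oxidation of alkoxydienes; new is the use of a cross-conjugated vinylogous ester enolate as the oxygen nucleophile, so that ring closure transposes the vinylogous ester and marks C7 for oxidation. The dihydrofuran closes by O1–C2 bond formation in the 5-exo-tet mode. C2 is set by inversion at the epoxide CH, the carbinol centre is carried over unchanged from the Sharpless epoxide, and C7 should be set by attack of DMDO on the face of the flat dienyl ether opposite the C2 substituent with its silyloxy-bearing quaternary carbon (2,7-trans). The step needs exo over endo opening (basic SN2 conditions favour the less substituted carbon, and C-alkylation would require a bridgehead alkene), the α′ and not the γ enolate (irreversible deprotonation, no proton source able to equilibrate it), and oxidation of the diene and not of the chain alkenes (the dialkoxydiene is far more nucleophilic at −78 °C, and the oxidisable amine is removed beforehand).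

**Step 6**
Reactants: 14 (2S,7R)-7-hydroxy-2-[(2S,5E)-2-hydroxy-6,10-dimethylundeca-5,9-dien-2-yl]-3,5,6,7-tetrahydro-1-benzofuran-4(2H)-one
Product: 15 (2S,7R)-2-[(2S,5E,9E)-2,11-dihydroxy-6,10-dimethylundeca-5,9-dien-2-yl]-7-hydroxy-3,5,6,7-tetrahydro-1-benzofuran-4(2H)-one
Conditions: SeO2 (0.3 equiv), tBuOOH (3 equiv), CH2Cl2, 0 °C → rt
Reagents that add atoms: selenium dioxide (oxygen carrier, catalytic), O=[Se]=O; tert-butyl hydroperoxide (terminal oxidant), CC(C)(C)OO
Why: selenium dioxide allylic oxidation (ene reaction, then [2,3]-sigmatropic shift) is selective for the E-methyl group of the terminal, least hindered and most electron-rich trisubstituted alkene, as in farnesyl systems, while the tetrasubstituted vinylogous ester alkene should not react and no stereocentre is touched.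

**Step 7**
Reactants: 15 (2S,7R)-2-[(2S,5E,9E)-2,11-dihydroxy-6,10-dimethylundeca-5,9-dien-2-yl]-7-hydroxy-3,5,6,7-tetrahydro-1-benzofuran-4(2H)-one
Product: 16 (2E,6E,10S)-10-hydroxy-10-[(2S,7R)-7-hydroxy-4-oxo-2,3,4,5,6,7-hexahydro-1-benzofuran-2-yl]-2,6-dimethylundeca-2,6-dienal
Conditions: TEMPO (10 mol%), PhI(OAc)2 (1.1 equiv), CH2Cl2, 0 °C → rt
Reagents that add atoms: none
Why: the TEMPO/PhI(OAc)2 oxidation is selective for the primary allylic alcohol over the secondary C7 and the tertiary alcohol and stops at the aldehyde with retention of the E geometry.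

**Step 8**
Reactants: 16 (2E,6E,10S)-10-hydroxy-10-[(2S,7R)-7-hydroxy-4-oxo-2,3,4,5,6,7-hexahydro-1-benzofuran-2-yl]-2,6-dimethylundeca-2,6-dienal
Product: 17 (2E,6E,10S)-10-hydroxy-10-[(2S,7R)-7-hydroxy-4-oxo-2,3,4,5,6,7-hexahydro-1-benzofuran-2-yl]-2,6-dimethylundeca-2,6-dienoic acid
Conditions: NaClO2, NaH2PO4, 2-methylbut-2-ene, tBuOH/H2O, 0 °C
Reagents that add atoms: sodium chlorite, [Na+].[O-]Cl=O
Why: the Pinnick oxidation converts the enal into the enoic acid under buffered conditions with 2-methylbut-2-ene as hypochlorite scavenger, which should leave the alkenes, the free alcohols and the vinylogous ester untouched.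

**Compound list**

1 | (2Z,6E)-farnesol | CC(C)=CCC/C(C)=C/CC/C(C)=C\CO | starting material
2 | [(2R,3S)-3-[(3E)-4,8-dimethylnona-3,7-dien-1-yl]-3-methyloxiran-2-yl]methanol | OC[C@H]1O[C@@]1(C)CC/C=C(C)/CCC=C(C)C | intermediate
3 | (2S,3S)-3-[(3E)-4,8-dimethylnona-3,7-dien-1-yl]-2-(iodomethyl)-3-methyloxirane | IC[C@H]1O[C@@]1(C)CC/C=C(C)/CCC=C(C)C | intermediate
4 | 1,5-dimethoxycyclohexa-1,4-diene | COC1=CCC=C(OC)C1 | starting material
5 | lithium 1,5-dimethoxycyclohexadienide (anion centred on the carbon between the two methoxy-bearing carbons) | [Li+].COC1=CCC=C(OC)[CH-]1 | intermediate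
6 | (2R,3S)-2-[(2,6-dimethoxycyclohexa-2,5-dien-1-yl)methyl]-3-[(3E)-4,8-dimethylnona-3,7-dien-1-yl]-3-methyloxirane | COC1=CCC=C(OC)C1C[C@H]2O[C@@]2(C)CC/C=C(C)/CCC=C(C)C | intermediate
7 | 2-{[(2R,3S)-3-[(3E)-4,8-dimethylnona-3,7-dien-1-yl]-3-methyloxiran-2-yl]methyl}-3-methoxycyclohex-3-en-1-one (both epimers at ring C2) | COC1=CCCC(=O)C1C[C@H]2O[C@@]2(C)CC/C=C(C)/CCC=C(C)C | intermediate
8 | 2-{[(2R,3S)-3-[(3E)-4,8-dimethylnona-3,7-dien-1-yl]-3-methyloxiran-2-yl]methyl}-3-methoxycyclohex-2-en-1-one | COC1=C(C[C@H]2O[C@@]2(C)CC/C=C(C)/CCC=C(C)C)C(=O)CCC1 | intermediate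
9 | lithium 5-methoxy-6-{[(2R,3S)-3-[(3E)-4,8-dimethylnona-3,7-dien-1-yl]-3-methyloxiran-2-yl]methyl}cyclohexa-1,5-dien-1-olate (kinetic α′-enolate of 8) | [Li+].COC1=C(C[C@H]2O[C@@]2(C)CC/C=C(C)/CCC=C(C)C)C([O-])=CCC1 | intermediate
10 | lithium (2S,5E)-2-[(2S)-4-methoxy-2,3,5,6-tetrahydro-1-benzofuran-2-yl]-6,10-dimethylundeca-5,9-dien-2-olate | [Li+].CC(C)=CCC/C(C)=C/CC[C@](C)([O-])[C@@H]1CC2=C(OC)CCC=C2O1 | intermediate
11 | {[(2S,5E)-2-[(2S)-4-methoxy-2,3,5,6-tetrahydro-1-benzofuran-2-yl]-6,10-dimethylundeca-5,9-dien-2-yl]oxy}trimethylsilane | CC(C)=CCC/C(C)=C/CC[C@](C)(O[Si](C)(C)C)[C@@H]1CC2=C(OC)CCC=C2O1 | intermediate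
12 | 7,7a-epoxide of 11, oxirane oxygen on the face opposite the C2 side chain | CC(C)=CCC/C(C)=C/CC[C@](C)(O[Si](C)(C)C)[C@@H]1CC2=C(OC)CC[C@H]3O[C@@]23O1 | intermediate
13 | lithium (2S,7R)-2-[(2S,5E)-6,10-dimethyl-2-(trimethylsilyloxy)undeca-5,9-dien-2-yl]-4-oxo-2,3,4,5,6,7-hexahydro-1-benzofuran-7-olate | [Li+].CC(C)=CCC/C(C)=C/CC[C@](C)(O[Si](C)(C)C)[C@@H]1CC2=C(O1)[C@H]([O-])CCC2=O | intermediate
14 | (2S,7R)-7-hydroxy-2-[(2S,5E)-2-hydroxy-6,10-dimethylundeca-5,9-dien-2-yl]-3,5,6,7-tetrahydro-1-benzofuran-4(2H)-one | C/C(=C\CC[C@](C)(O)[C@@H]1CC2=C(O1)[C@H](O)CCC2=O)CCC=C(C)C | intermediate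
15 | (2S,7R)-2-[(2S,5E,9E)-2,11-dihydroxy-6,10-dimethylundeca-5,9-dien-2-yl]-7-hydroxy-3,5,6,7-tetrahydro-1-benzofuran-4(2H)-one | C/C(=C\CC[C@](C)(O)[C@@H]1CC2=C(O1)[C@H](O)CCC2=O)CC/C=C(\C)CO | intermediate
16 | (2E,6E,10S)-10-hydroxy-10-[(2S,7R)-7-hydroxy-4-oxo-2,3,4,5,6,7-hexahydro-1-benzofuran-2-yl]-2,6-dimethylundeca-2,6-dienal | C/C(=C\CC[C@](C)(O)[C@@H]1CC2=C(O1)[C@H](O)CCC2=O)CC/C=C(\C)C=O | intermediate
17 | (2E,6E,10S)-10-hydroxy-10-[(2S,7R)-7-hydroxy-4-oxo-2,3,4,5,6,7-hexahydro-1-benzofuran-2-yl]-2,6-dimethylundeca-2,6-dienoic acid | C/C(=C\CC[C@](C)(O)[C@@H]1CC2=C(O1)[C@H](O)CCC2=O)CC/C=C(\C)C(=O)O | target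

**Step count and risks**

Total step count: 8. Longest linear sequence: 8 steps (1 → 17); diene 4 is used as purchased.

Steps most likely to fail:

1. Step 5 (Proposed new method). The most likely failure is low facial selectivity in the oxidation of the dienyl ether 11, because the C2 substituent that must steer DMDO is three bonds away from C7; partial equilibration of the enolate before ring closure would in addition return material without the C7 oxygen. Fallback (known chemistry, stereochemical correction instead of substrate control): the fallback sets out from 8, with step 5 run as written. The unwanted epimer (2S,7S)-7-hydroxy-2-[(2S,5E)-2-hydroxy-6,10-dimethylundeca-5,9-dien-2-yl]-3,5,6,7-tetrahydro-1-benzofuran-4(2H)-one F1 would be separated and inverted at C7 by a Mitsunobu reaction (PPh3, diisopropyl azodicarboxylate, 4-nitrobenzoic acid, THF, 0 °C; the tertiary alcohol does not react) to (2S,7R)-2-[(2S,5E)-2-hydroxy-6,10-dimethylundeca-5,9-dien-2-yl]-4-oxo-2,3,4,5,6,7-hexahydro-1-benzofuran-7-yl 4-nitrobenzoate F2. Methanolysis (K2CO3 cat., MeOH, 0 °C) would return the route at 14.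

2. Step 4. Over-hydrolysis to the free 1,3-dione, or ring closure through the extended enolate during the DBU stage, would open the epoxide prematurely and give the bicyclic ketone without the C7 handle. Fallback (no acid and no free dione; the ring is brought in as a preformed vinylogous ester): the fallback sets out from iodide 3. Commercial 3-methoxycyclohex-2-en-1-one would be iodinated (I2, pyridine, CH2Cl2) to 2-iodo-3-methoxycyclohex-2-en-1-one F3 and converted by iodine–magnesium exchange (iPrMgCl·LiCl, THF, −40 °C) into (2-methoxy-6-oxocyclohex-1-en-1-yl)magnesium chloride F4. Copper-catalysed coupling (Li2CuCl4, THF, −40 → 0 °C) with 3 would return the route at 8.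

3. Step 6. Incomplete conversion and competing oxidation at the allylic CH2 groups of the internal alkene, on a polyfunctional late intermediate, would erode material. Fallback (olefin metathesis instead of C–H oxidation): the fallback sets out from 14. Cross-metathesis with excess methacrolein (second-generation Hoveyda–Grubbs catalyst, CH2Cl2, 40 °C) should exchange the terminal isopropylidene for the E-enal and return the route at 16, so that step 7 is skipped.

**Further compounds**

F1 | step 5 | (2S,7S)-7-hydroxy-2-[(2S,5E)-2-hydroxy-6,10-dimethylundeca-5,9-dien-2-yl]-3,5,6,7-tetrahydro-1-benzofuran-4(2H)-one | C/C(=C\CC[C@](C)(O)[C@@H]1CC2=C(O1)[C@@H](O)CCC2=O)CCC=C(C)C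
F2 | step 5 | (2S,7R)-2-[(2S,5E)-2-hydroxy-6,10-dimethylundeca-5,9-dien-2-yl]-4-oxo-2,3,4,5,6,7-hexahydro-1-benzofuran-7-yl 4-nitrobenzoate | C/C(=C\CC[C@](C)(O)[C@@H]1CC2=C(O1)[C@H](OC(=O)c3ccc(cc3)[N+](=O)[O-])CCC2=O)CCC=C(C)C
F3 | step 4 | 2-iodo-3-methoxycyclohex-2-en-1-one | COC1=C(I)C(=O)CCC1
F4 | step 4 | (2-methoxy-6-oxocyclohex-1-en-1-yl)magnesium chloride | COC1=C([Mg]Cl)C(=O)CCC1
F0 | step 6 | none | none
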